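The route rests on disconnecting C1–C10 in ring A. In ring B the oxygen-bearing C9 lies between two methylated carbons, C8 and C10, so ring B maps onto 2,6-dimethylphenol. Its phenolate is alkylated at the methyl-bearing ortho carbon C10 by a C1 iodide on a tether that runs from C5 through the gem-dimethyl C4 and the silyloxylated C3. This one step closes ring A, creates the quaternary C10 stereocentre under control of C3 and leaves C9 as the ketone of a cyclohexa-2,4-dienone. The precursor is a flat meta-substituted phenol, 3-[(3S)-3-silyloxy-5-iodo-2-methylpentan-2-yl]-2,6-dimethylphenol, whose only stereocentre comes from an asymmetric allylation.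

Key step: step 10

Remark 1: labdane numbering is used throughout (decalin C1–C10, side chain C11–C16); the target is 3β-acetoxy-9α-hydroxylabd-13-en-16,15-olide, (3S,5S,8R,9R,10S).
Remark 2: enolates, phenolates, alkoxides and acetylides formed by simple deprotonation are treated as reagent states of their parent compounds and are not numbered; (−)-Ipc2BOMe is the enantiomer derived from (+)-α-pinene.

Step 1
Reactants: 1 3-amino-2,6-dimethylphenol
Product: 3 3-bromo-2,6-dimethylphenol, via diazonium bromide 2 (not isolated)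
Conditions: NaNO2, 48% aq. HBr, 0 °C; then CuBr, 48% aq. HBr, 70 °C
Reagents that add atoms: hydrobromic acid (Br); CuBr ([Cu]Br); NaNO2 ([Na+].[O-]N=O, nitrogen of 2 only)
Why: Sandmeyer reaction: diazotisation of the anilinium salt in strong acid outruns ring nitrosation and azo coupling of the un-ionised phenol, and CuBr replaces N2 by bromine at the same carbon.

Step 2
Reactants: 3 3-bromo-2,6-dimethylphenol
Product: 4 2-(benzyloxy)-4-bromo-1,3-dimethylbenzene
Conditions: BnBr, K2CO3, DMF, 60 °C
Reagents that add atoms: benzyl bromide (BrCc1ccccc1)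
Why: Williamson ether synthesis; the phenol is masked before strongly basic enolate chemistry, and the benzyl group can later be removed by hydrogenolysis without touching a silyl ether.

Step 3
Reactants: 4 2-(benzyloxy)-4-bromo-1,3-dimethylbenzene; 5 methyl isobutyrate
Product: 6 methyl 2-[3-(benzyloxy)-2,4-dimethylphenyl]-2-methylpropanoate
Conditions: Cy2NLi (1.3 equiv), Pd(dba)2 (2 mol %), P(t-Bu)3 (2 mol %), toluene, rt
Reagents that add atoms: none
Why: Palladium-catalysed α-arylation of an ester enolate: the lithium enolate of 5 couples with the aryl bromide to form the quaternary C4–C5 bond, and the bulky electron-rich phosphine tolerates the single ortho methyl group.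

Step 4
Reactants: 6 methyl 2-[3-(benzyloxy)-2,4-dimethylphenyl]-2-methylpropanoate
Product: 7 2-[3-(benzyloxy)-2,4-dimethylphenyl]-2-methylpropanal
Conditions: i-Bu2AlH (1.1 equiv), CH2Cl2, −78 °C
Reagents that add atoms: none
Why: Partial ester reduction: the aluminium hemiacetal of the α-quaternary ester is stable at −78 °C and releases the non-enolisable aldehyde only on work-up.

Step 5
Reactants: 7 2-[3-(benzyloxy)-2,4-dimethylphenyl]-2-methylpropanal; 8 allylmagnesium bromide
Product: 9 (3S)-2-[3-(benzyloxy)-2,4-dimethylphenyl]-2-methylhex-5-en-3-ol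
Conditions: (−)-Ipc2BOMe, 8, Et2O, −78 °C → rt; then 7, −78 °C; then NaOH, H2O2
Reagents that add atoms: none
Why: Brown asymmetric allylboration: the B-allyldiisopinocampheylborane from (+)-α-pinene should add through a chair Zimmerman–Traxler transition state to the Si face of the α-quaternary aldehyde, as it does with pivalaldehyde, setting C3 as S.

Step 6
Reactants: 9 (3S)-2-[3-(benzyloxy)-2,4-dimethylphenyl]-2-methylhex-5-en-3-ol
Product: 10 tert-butyl{[(3S)-2-[3-(benzyloxy)-2,4-dimethylphenyl]-2-methylhex-5-en-3-yl]oxy}dimethylsilane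
Conditions: TBSOTf, 2,6-lutidine, CH2Cl2, 0 °C → rt
Reagents that add atoms: tert-butyldimethylsilyl triflate (CC(C)(C)[Si](C)(C)OS(=O)(=O)C(F)(F)F)
Why: Silylation with a silyl triflate, which is reactive enough for the neopentyl-type secondary alcohol and gives the ether that later steers the ring closure.

Step 7
Reactants: 10 tert-butyl{[(3S)-2-[3-(benzyloxy)-2,4-dimethylphenyl]-2-methylhex-5-en-3-yl]oxy}dimethylsilane
Product: 12 (3S)-4-[3-(benzyloxy)-2,4-dimethylphenyl]-3-[(tert-butyldimethylsilyl)oxy]-4-methylpentan-1-ol, via ozonide 11 (not isolated)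
Conditions: O3, CH2Cl2, −78 °C (Sudan Red 7B end point); then NaBH4, MeOH, −78 → 0 °C
Reagents that add atoms: ozone ([O-][O+]=O)
Why: Ozonolysis with hydride reduction of the ozonide: the monosubstituted alkene reacts far faster with ozone than the hindered alkoxyarene, and the indicator dye marks the end point, leaving C1 as a primary alcohol.

Step 8
Reactants: 12 (3S)-4-[3-(benzyloxy)-2,4-dimethylphenyl]-3-[(tert-butyldimethylsilyl)oxy]-4-methylpentan-1-ol
Product: 13 3-{(3S)-3-[(tert-butyldimethylsilyl)oxy]-5-hydroxy-2-methylpentan-2-yl}-2,6-dimethylphenol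
Conditions: H2 (1 atm), 10% Pd/C, EtOAc, rt
Reagents that add atoms: none
Why: Catalytic hydrogenolysis of the benzyl aryl ether under neutral conditions that spare the silyl ether; the phenol is freed before the iodide is introduced so that no C–I bond meets hydrogen and palladium.

Step 9
Reactants: 13 3-{(3S)-3-[(tert-butyldimethylsilyl)oxy]-5-hydroxy-2-methylpentan-2-yl}-2,6-dimethylphenol
Product: 14 3-{(3S)-3-[(tert-butyldimethylsilyl)oxy]-5-iodo-2-methylpentan-2-yl}-2,6-dimethylphenol
Conditions: I2, PPh3, imidazole, CH2Cl2, 0 °C → rt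
Reagents that add atoms: iodine (II)
Why: Appel-type iodination converts only the primary aliphatic alcohol, because an aryloxyphosphonium ion cannot be displaced and imidazole is too weak a base to ionise the phenol and start the cyclisation early.

Step 10
Reactants: 14 3-{(3S)-3-[(tert-butyldimethylsilyl)oxy]-5-iodo-2-methylpentan-2-yl}-2,6-dimethylphenol
Product: 15 (6S,8aS)-6-[(tert-butyldimethylsilyl)oxy]-2,5,5,8a-tetramethyl-6,7,8,8a-tetrahydronaphthalen-1(5H)-one (labdane numbering: 3β-silyloxy-5,7-dien-9-one with 10β-methyl)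
Conditions: t-BuOK (1.05 equiv), degassed t-BuOH–THF, 0.01 M, 25 → 60 °C
Reagents that add atoms: none
Why: t-BuOK converts 14 into its potassium phenolate, whose ortho carbon C10 displaces iodide from C1 in an intramolecular SN2 reaction; the closest known reaction type is alkylative dearomatisation of phenolates by aryl participation of the Ar2-6 kind, which here stops at the cyclohexa-2,4-dienone because C10 carries a methyl group and cannot re-aromatise. Ring A closes in the 6-exo-tet mode through a chair-like transition state in which C1 approaches C10 perpendicular to the aromatic plane. The new C10 stereocentre is controlled by C3: the chair that keeps the C3 silyloxy group equatorial should put C1 on the α-face and the methyl group β, whereas the other chair would hold an axial silyloxy group syn to the C1 methylene and within van der Waals contact of the departing iodide. The step needs C- over O-alkylation and C10 over C8 and C6: the meta relationship of tether and oxygen rules out O-alkylation and attack at C8, and closure at the para carbon C6 would force a C4 methyl group to eclipse the C10 methyl group, whereas the ground-state rotamer with C3 out of plane beside C10 is already the reactive one. High dilution in tert-butanol suppresses intermolecular O-alkylation, and the fully substituted diene termini C5 and C8 should protect 15 from Diels–Alder dimerisation.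

Step 11
Reactants: 15 (6S,8aS)-6-[(tert-butyldimethylsilyl)oxy]-2,5,5,8a-tetramethyl-6,7,8,8a-tetrahydronaphthalen-1(5H)-one
Product: 17 (2R,4aS,6S,8aS)-6-[(tert-butyldimethylsilyl)oxy]-2,5,5,8a-tetramethyloctahydronaphthalen-1(2H)-one (labdane numbering: 3β-silyloxy-9-ketone with 5α-H and 8α-methyl), via 8β-methyl ketone 16 (not isolated)
Conditions: H2 (4 atm), 10% Pd/C, EtOAc, rt; filter; then NaOMe, MeOH, 50 °C
Reagents that add atoms: none
Why: Heterogeneous hydrogenation followed by base epimerisation: both alkenes should take up hydrogen from the α-face because the β-face is screened by the axial C10 and 4β methyl groups, which fixes 5α-H (trans fusion), and enolisation then moves the C8 methyl from the axial β to the equatorial α position, relieving its 1,3-diaxial clash with the C10 methyl.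

Step 12
Reactants: 17 (2R,4aS,6S,8aS)-6-[(tert-butyldimethylsilyl)oxy]-2,5,5,8a-tetramethyloctahydronaphthalen-1(2H)-one
Product: 18 3β-[(tert-butyldimethylsilyl)oxy]-4,4,8α,10β-tetramethyl-9-methylidene-trans-decalin (5α-H)
Conditions: Ph3PCH3Br, t-BuOK, toluene, 90 °C
Reagents that add atoms: methyltriphenylphosphonium bromide (C[P+](c1ccccc1)(c1ccccc1)c1ccccc1.[Br-])
Why: Wittig methylenation: the non-stabilised ylide generated with t-BuOK in hot toluene olefinates hindered ketones, and any enolisation at C8 returns the stable equatorial epimer.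

Step 13
Reactants: 18 3β-[(tert-butyldimethylsilyl)oxy]-4,4,8α,10β-tetramethyl-9-methylidene-trans-decalin
Product: 19 spiro-oxirane of 18 at C9 with the oxygen α and C11 β (9α,11-epoxide)
Conditions: mCPBA, NaHCO3, CH2Cl2, 0 °C
Reagents that add atoms: 3-chloroperbenzoic acid (OOC(=O)c1cccc(Cl)c1)
Why: Prilezhaev epoxidation: the peracid should attack the exocyclic C9=C11 bond from the α-face, anti to the adjacent axial C10 methyl group, so the oxygen becomes 9α and C11 stays β (equatorial).

Step 14
Reactants: 19 9α,11-epoxide; 20 1-(trimethylsilyl)propyne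
Product: 22 3β-[(tert-butyldimethylsilyl)oxy]-15,16-dinorlabd-13-yn-9α-ol, via silylalkyne 21 (not isolated)
Conditions: 20, n-BuLi, TMEDA, THF, −20 °C; then 19, 0 → 45 °C; then MeOH, K2CO3, rt
Reagents that add atoms: none
Why: Propargylation of an epoxide: lithiated 20 opens the oxirane by SN2 at the unsubstituted carbon C11, so the C9–O bond and its α-configuration are untouched, and basic methanolysis then removes the alkynyl silyl group.

Step 15
Reactants: 22 3β-[(tert-butyldimethylsilyl)oxy]-15,16-dinorlabd-13-yn-9α-ol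
Product: 23 3β-[(tert-butyldimethylsilyl)oxy]-16-norlabd-13-yne-9α,15-diol
Conditions: n-BuLi (2.2 equiv), THF, −78 → 0 °C; then (CH2O)n, 0 °C → rt
Reagents that add atoms: paraformaldehyde, reacting as formaldehyde (C=O)
Why: Alkynylation of formaldehyde: the lithium acetylide of the alkoxide–acetylide dianion adds to monomeric formaldehyde, giving the 2-alkyn-1-ol whose hydroxyl directs the next step.

Step 16
Reactants: 23 3β-[(tert-butyldimethylsilyl)oxy]-16-norlabd-13-yne-9α,15-diol
Product: 25 (13Z)-3β-[(tert-butyldimethylsilyl)oxy]-13-iodo-16-norlabd-13-ene-9α,15-diol, via alkenylalanate 24 (not isolated)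
Conditions: NaAlH2(OCH2CH2OMe)2 (3 equiv), THF, 0 °C → rt; EtOAc; then I2, THF, −78 → 0 °C
Reagents that add atoms: iodine (II)
Why: Hydroxyl-directed trans-hydroalumination of a propargylic alcohol: hydride goes to C14 and aluminium to C13 within a five-membered alkoxyalanate, and iodinolysis with retention gives the Z-iodoalkene with iodine on C13 cis to the hydroxymethyl group.

Step 17
Reactants: 25 (13Z)-3β-[(tert-butyldimethylsilyl)oxy]-13-iodo-16-norlabd-13-ene-9α,15-diol
Product: 26 3β-[(tert-butyldimethylsilyl)oxy]-9α-hydroxylabd-13-en-16,15-olide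
Conditions: Pd(PPh3)4 (5 mol %), CO (1 atm), K2CO3, THF, 50 °C
Reagents that add atoms: carbon monoxide ([C-]#[O+])
Why: Palladium-catalysed carbonylative lactonisation of a Z-3-iodoallylic alcohol: oxidative addition, CO insertion and capture of the acylpalladium by the cis primary hydroxyl close the 2(5H)-furanone faster than the hindered tertiary C9 hydroxyl can intervene.

Step 18
Reactants: 26 3β-[(tert-butyldimethylsilyl)oxy]-9α-hydroxylabd-13-en-16,15-olide
Product: 27 3β,9α-dihydroxylabd-13-en-16,15-olide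
Conditions: 48% aq. HF, MeCN, rt
Reagents that add atoms: none
Why: Fluoride-driven silyl ether cleavage under mildly acidic conditions that leave the base-sensitive butenolide and the tertiary alcohol untouched.

Step 19
Reactants: 27 3β,9α-dihydroxylabd-13-en-16,15-olide
Product: 28 3β-acetoxy-9α-hydroxylabd-13-en-16,15-olide (CNP0117645.1)
Conditions: Ac2O, pyridine, DMAP (cat.), CH2Cl2, rt
Reagents that add atoms: acetic anhydride (CC(=O)OC(C)=O)
Why: DMAP-catalysed acylation selective for the equatorial secondary 3β-hydroxyl; the axial tertiary 9α-hydroxyl flanked by C8 and C10 substituents should not react under these conditions.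

Compound list
1 | 3-amino-2,6-dimethylphenol | Cc1ccc(N)c(C)c1O | starting material
2 | 3-hydroxy-2,4-dimethylbenzenediazonium bromide | Cc1ccc([N+]#N)c(C)c1O.[Br-] | intermediate
3 | 3-bromo-2,6-dimethylphenol | Cc1ccc(Br)c(C)c1O | intermediate
4 | 2-(benzyloxy)-4-bromo-1,3-dimethylbenzene | Cc1ccc(Br)c(C)c1OCc1ccccc1 | intermediate
5 | methyl isobutyrate | COC(=O)C(C)C | starting material
6 | methyl 2-[3-(benzyloxy)-2,4-dimethylphenyl]-2-methylpropanoate | COC(=O)C(C)(C)c1ccc(C)c(OCc2ccccc2)c1C | intermediate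
7 | 2-[3-(benzyloxy)-2,4-dimethylphenyl]-2-methylpropanal | O=CC(C)(C)c1ccc(C)c(OCc2ccccc2)c1C | intermediate
8 | allylmagnesium bromide | C=CC[Mg]Br | starting material
9 | (3S)-2-[3-(benzyloxy)-2,4-dimethylphenyl]-2-methylhex-5-en-3-ol | C=CC[C@H](O)C(C)(C)c1ccc(C)c(OCc2ccccc2)c1C | intermediate
10 | tert-butyl{[(3S)-2-[3-(benzyloxy)-2,4-dimethylphenyl]-2-methylhex-5-en-3-yl]oxy}dimethylsilane | C=CC[C@H](O[Si](C)(C)C(C)(C)C)C(C)(C)c1ccc(C)c(OCc2ccccc2)c1C | intermediate
11 | 3-{(2S)-3-[3-(benzyloxy)-2,4-dimethylphenyl]-2-[(tert-butyldimethylsilyl)oxy]-3-methylbutyl}-1,2,4-trioxolane (ozonide of 10) | CC(C)(C)[Si](C)(C)O[C@@H](CC1OCOO1)C(C)(C)c1ccc(C)c(OCc2ccccc2)c1C | intermediate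
12 | (3S)-4-[3-(benzyloxy)-2,4-dimethylphenyl]-3-[(tert-butyldimethylsilyl)oxy]-4-methylpentan-1-ol | OCC[C@H](O[Si](C)(C)C(C)(C)C)C(C)(C)c1ccc(C)c(OCc2ccccc2)c1C | intermediate
13 | 3-{(3S)-3-[(tert-butyldimethylsilyl)oxy]-5-hydroxy-2-methylpentan-2-yl}-2,6-dimethylphenol | OCC[C@H](O[Si](C)(C)C(C)(C)C)C(C)(C)c1ccc(C)c(O)c1C | intermediate
14 | 3-{(3S)-3-[(tert-butyldimethylsilyl)oxy]-5-iodo-2-methylpentan-2-yl}-2,6-dimethylphenol | ICC[C@H](O[Si](C)(C)C(C)(C)C)C(C)(C)c1ccc(C)c(O)c1C | intermediate
15 | (6S,8aS)-6-[(tert-butyldimethylsilyl)oxy]-2,5,5,8a-tetramethyl-6,7,8,8a-tetrahydronaphthalen-1(5H)-one | CC(C)(C)[Si](C)(C)O[C@H]1CC[C@@]2(C)C(=CC=C(C)C2=O)C1(C)C | intermediate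
16 | (2S,4aS,6S,8aS)-6-[(tert-butyldimethylsilyl)oxy]-2,5,5,8a-tetramethyloctahydronaphthalen-1(2H)-one (8β-methyl epimer, 5α-H) | CC(C)(C)[Si](C)(C)O[C@H]1CC[C@@]2(C)[C@@H](CC[C@H](C)C2=O)C1(C)C | intermediate
17 | (2R,4aS,6S,8aS)-6-[(tert-butyldimethylsilyl)oxy]-2,5,5,8a-tetramethyloctahydronaphthalen-1(2H)-one (8α-methyl, 5α-H) | CC(C)(C)[Si](C)(C)O[C@H]1CC[C@@]2(C)[C@@H](CC[C@@H](C)C2=O)C1(C)C | intermediate
18 | 3β-[(tert-butyldimethylsilyl)oxy]-4,4,8α,10β-tetramethyl-9-methylidene-trans-decalin (5α-H) | CC(C)(C)[Si](C)(C)O[C@H]1CC[C@@]2(C)[C@@H](CC[C@@H](C)C2=C)C1(C)C | intermediate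
19 | 9α,11-epoxide of 18 (spiro-oxirane at C9, oxygen α, C11 β) | CC(C)(C)[Si](C)(C)O[C@H]1CC[C@@]2(C)[C@@H](CC[C@@H](C)[C@]23CO3)C1(C)C | intermediate
20 | 1-(trimethylsilyl)propyne | CC#C[Si](C)(C)C | starting material
21 | 3β-[(tert-butyldimethylsilyl)oxy]-14-(trimethylsilyl)-15,16-dinorlabd-13-yn-9α-ol | CC(C)(C)[Si](C)(C)O[C@H]1CC[C@@]2(C)[C@@H](CC[C@@H](C)[C@]2(O)CCC#C[Si](C)(C)C)C1(C)C | intermediate
22 | 3β-[(tert-butyldimethylsilyl)oxy]-15,16-dinorlabd-13-yn-9α-ol | CC(C)(C)[Si](C)(C)O[C@H]1CC[C@@]2(C)[C@@H](CC[C@@H](C)[C@]2(O)CCC#C)C1(C)C | intermediate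
23 | 3β-[(tert-butyldimethylsilyl)oxy]-16-norlabd-13-yne-9α,15-diol | CC(C)(C)[Si](C)(C)O[C@H]1CC[C@@]2(C)[C@@H](CC[C@@H](C)[C@]2(O)CCC#CCO)C1(C)C | intermediate
24 | disodium salt of the cyclic C13–Al–O15 alkenylalanate of 23 (idealised) | CC(C)(C)[Si](C)(C)O[C@H]1CC[C@@]2(C)[C@@H](CC[C@@H](C)[C@]2([O-])CCC2=CCO[Al-]2(OCCOC)OCCOC)C1(C)C.[Na+].[Na+] | intermediate
25 | (13Z)-3β-[(tert-butyldimethylsilyl)oxy]-13-iodo-16-norlabd-13-ene-9α,15-diol | CC(C)(C)[Si](C)(C)O[C@H]1CC[C@@]2(C)[C@@H](CC[C@@H](C)[C@]2(O)CC/C(I)=C/CO)C1(C)C | intermediate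
26 | 3β-[(tert-butyldimethylsilyl)oxy]-9α-hydroxylabd-13-en-16,15-olide | CC(C)(C)[Si](C)(C)O[C@H]1CC[C@@]2(C)[C@@H](CC[C@@H](C)[C@]2(O)CCC2=CCOC2=O)C1(C)C | intermediate
27 | 3β,9α-dihydroxylabd-13-en-16,15-olide | O[C@H]1CC[C@@]2(C)[C@@H](CC[C@@H](C)[C@]2(O)CCC2=CCOC2=O)C1(C)C | intermediate
28 | (3S,5S,8R,9R,10S)-3β-acetoxy-9α-hydroxylabd-13-en-16,15-olide (CNP0117645.1) | CC(=O)O[C@H]1CC[C@@]2(C)[C@@H](CC[C@@H](C)[C@]2(O)CCC2=CCOC2=O)C1(C)C | target

Total step count: 19 steps. Longest linear sequence: 19 steps (1 → 28).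

Steps most likely to fail

Step 10. The ring may close through the alternative chair, which puts the silyloxy group axial and alkylates the opposite face of C10, so that facial selectivity is low or inverted. The stereochemical relay is then reversed and C3 corrected afterwards. Setting out from aldehyde 7, allylboration with the antipodal reagent made from (+)-Ipc2BOMe gives the (3R)-homoallylic alcohol F1. The operations of steps 6–9 then lead through silyl ether F2, ozonide F3 (not isolated), primary alcohol F4 and phenol F5 to iodophenol F6. Closure through the axial-silyloxy chair should now deliver the (3R,10S)-dienone F7. Hydrogenation and epimerisation as in step 11 give, by way of the 8β-methyl ketone F8 (not isolated), the 3α-silyloxy ketone F9. Desilylation (aq. HF, MeCN) gives hydroxy ketone F10, and Dess–Martin oxidation gives the 3,9-dione F11. NaBH4 should reduce only the less hindered C3 carbonyl, by axial hydride delivery, to the equatorial 3β-hydroxy ketone F12. Silylation with TBSOTf returns the material to the route at 17.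

Step 11. Hydrogenation of the C5=C6 bond, which lies between two quaternary carbons, may stall or lose facial selectivity. Setting out from dienone 15, dissolving-metal reduction (Li, liquid NH3, THF, t-BuOH, −78 °C; NH4Cl) should protonate the dienolate terminus C5 axially from the α-face and give the trans-fused β,γ-unsaturated ketone F13 (C6=C7, C8 as an epimer mixture). Its unhindered disubstituted alkene is then hydrogenated (H2, Pd/C, EtOAc), and NaOMe in MeOH equilibrates C8, returning to the route at 17.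

Step 14. SN2 opening at the neopentyl-like C11 may be slow, letting the basic reagent isomerise the oxirane to an allylic alcohol or the lithium cation rearrange it to the C9 aldehyde. Setting out from epoxide 19, excess dimethylsulfonium methylide (Me3SI, n-BuLi, THF, −10 °C → rt) opens the oxirane at C11 to sulfonium betaine F14 (not isolated), which loses dimethyl sulfide to give the 9α-hydroxy-9β-vinyl compound F15. Hydroboration with excess 9-BBN-H places boron on C12 and gives alkylborane F16 (not isolated). B-alkyl Suzuki–Miyaura coupling with 3-bromofuran-2(5H)-one (O=C1OCC=C1Br; PdCl2(dppf), AsPh3, Cs2CO3, DMF–H2O, rt) forms the C12–C13 bond and returns to the route at butenolide 26, bypassing steps 14–17.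

Further compounds
F1 | step 10 | (3R)-2-[3-(benzyloxy)-2,4-dimethylphenyl]-2-methylhex-5-en-3-ol | C=CC[C@@H](O)C(C)(C)c1ccc(C)c(OCc2ccccc2)c1C
F2 | step 10 | tert-butyl{[(3R)-2-[3-(benzyloxy)-2,4-dimethylphenyl]-2-methylhex-5-en-3-yl]oxy}dimethylsilane | C=CC[C@@H](O[Si](C)(C)C(C)(C)C)C(C)(C)c1ccc(C)c(OCc2ccccc2)c1C
F3 | step 10 | 3-{(2R)-3-[3-(benzyloxy)-2,4-dimethylphenyl]-2-[(tert-butyldimethylsilyl)oxy]-3-methylbutyl}-1,2,4-trioxolane | CC(C)(C)[Si](C)(C)O[C@H](CC1OCOO1)C(C)(C)c1ccc(C)c(OCc2ccccc2)c1C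
F4 | step 10 | (3R)-4-[3-(benzyloxy)-2,4-dimethylphenyl]-3-[(tert-butyldimethylsilyl)oxy]-4-methylpentan-1-ol | OCC[C@@H](O[Si](C)(C)C(C)(C)C)C(C)(C)c1ccc(C)c(OCc2ccccc2)c1C
F5 | step 10 | 3-{(3R)-3-[(tert-butyldimethylsilyl)oxy]-5-hydroxy-2-methylpentan-2-yl}-2,6-dimethylphenol | OCC[C@@H](O[Si](C)(C)C(C)(C)C)C(C)(C)c1ccc(C)c(O)c1C
F6 | step 10 | 3-{(3R)-3-[(tert-butyldimethylsilyl)oxy]-5-iodo-2-methylpentan-2-yl}-2,6-dimethylphenol | ICC[C@@H](O[Si](C)(C)C(C)(C)C)C(C)(C)c1ccc(C)c(O)c1C
F7 | step 10 | (6R,8aS)-6-[(tert-butyldimethylsilyl)oxy]-2,5,5,8a-tetramethyl-6,7,8,8a-tetrahydronaphthalen-1(5H)-one (3α-silyloxy, 10β-methyl) | CC(C)(C)[Si](C)(C)O[C@@H]1CC[C@@]2(C)C(=CC=C(C)C2=O)C1(C)C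
F8 | step 10 | 3α-silyloxy-8β-methyl-5α-H epimer of ketone 17 | CC(C)(C)[Si](C)(C)O[C@@H]1CC[C@@]2(C)[C@@H](CC[C@H](C)C2=O)C1(C)C
F9 | step 10 | 3α-silyloxy epimer of ketone 17 (8α-methyl, 5α-H) | CC(C)(C)[Si](C)(C)O[C@@H]1CC[C@@]2(C)[C@@H](CC[C@@H](C)C2=O)C1(C)C
F10 | step 10 | 3α-hydroxy-4,4,8α,10β-tetramethyl-trans-decalin-9-one | O[C@@H]1CC[C@@]2(C)[C@@H](CC[C@@H](C)C2=O)C1(C)C
F11 | step 10 | 4,4,8α,10β-tetramethyl-trans-decalin-3,9-dione | O=C1CC[C@@]2(C)[C@@H](CC[C@@H](C)C2=O)C1(C)C
F12 | step 10 | 3β-hydroxy-4,4,8α,10β-tetramethyl-trans-decalin-9-one | O[C@H]1CC[C@@]2(C)[C@@H](CC[C@@H](C)C2=O)C1(C)C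
F13 | step 11 | 3β-[(tert-butyldimethylsilyl)oxy]-4,4,8,10β-tetramethyl-5α-H-octal-6-en-9-one (C8 epimer mixture) | CC(C)(C)[Si](C)(C)O[C@H]1CC[C@@]2(C)[C@@H](C=CC(C)C2=O)C1(C)C
F14 | step 14 | sulfonium alkoxide betaine from 19 (C12 bearing the dimethylsulfonio group) | CC(C)(C)[Si](C)(C)O[C@H]1CC[C@@]2(C)[C@@H](CC[C@@H](C)[C@]2([O-])CC[S+](C)C)C1(C)C
F15 | step 14 | 3β-[(tert-butyldimethylsilyl)oxy]-13,14,15,16-tetranorlabd-11-en-9α-ol (9β-vinyl carbinol) | CC(C)(C)[Si](C)(C)O[C@H]1CC[C@@]2(C)[C@@H](CC[C@@H](C)[C@]2(O)C=C)C1(C)C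
F16 | step 14 | B-alkyl-9-borabicyclo[3.3.1]nonane from F15 (boron on C12; idealised with free 9-hydroxyl) | CC(C)(C)[Si](C)(C)O[C@H]1CC[C@@]2(C)[C@@H](CC[C@@H](C)[C@]2(O)CCB2C3CCCC2CCC3)C1(C)C
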